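**Retrosynthetic overview**
1. The 5'-OH goes in last, by ortho-oxygenation of the 4'-phenol through an ortho-quinone. Ring B is therefore bought as 2,4-dihydroxybenzoic acid and no catechol needs protection.
2. Oxepine: the aryl O–C(=CMe2) bond comes from a copper-catalysed intramolecular O-vinylation of a 3-(2-bromoprenyl) side chain.
3. Dimethylpyran: DDQ ortho-quinone methide/oxa-6π closure of the C8 prenyl group of a 6,8-diprenyl-5,7-dihydroxyflavone.
4. Key disconnection: pyrone ring C and both new bonds at C3 are made in one flask (C-alkylation, C-aroylation, cyclodehydration) from an unprotected, mirror-symmetric 3,5-diprenyl acylphloroglucinol. Its two ortho OH groups are equivalent, so ring closure breaks the symmetry without any regiochemical choice.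
5. Ring order: A and B bought, then pyrone C, then dimethylpyran, then oxepine.

Assumption: the SMILES contains no stereocentre and no stereogenic double bond, so the target is achiral and no stereocontrol is needed.

**Step 1**
Reactants: 1 2,4,6-trihydroxyacetophenone; 2 prenyl bromide (1-bromo-3-methylbut-2-ene, 2.1 equiv)
Product: 3 1-[2,4,6-trihydroxy-3,5-bis(3-methylbut-2-enyl)phenyl]ethanone
Conditions: KOH (2.2 equiv), H2O, 0 °C to rt
Reagents that add atoms: none
Why: Nuclear C-prenylation of the ambident phloroglucinol phenolate in water (the deoxyhumulone-type alkylation) puts one prenyl group on each of the two equivalent free ring carbons, keeps the mirror plane and creates no stereocentre.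

**Step 2**
Reactants: 4 3-methylbuta-1,2-diene
Product: 6 1,2-dibromo-3-methylbut-2-ene, via 2,3-dibromo-3-methylbut-1-ene 5 (not isolated)
Conditions: Br2 (1.0 equiv), CH2Cl2, −78 °C to rt, 12 h
Reagents that add atoms: bromine, BrBr
Why: Electrophilic bromine addition to the more substituted allene double bond gives the tertiary allylic dibromide 5, which equilibrates by allylic bromide shift to the primary bromide carrying the tetrasubstituted alkene, and no alkene geometry arises because the terminus bears two methyl groups.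

**Step 3**
Reactants: 7 2,4-dihydroxybenzoic acid
Product: 8 tert-butyldimethylsilyl 2,4-bis(tert-butyldimethylsilyloxy)benzoate
Conditions: TBSCl (3.5 equiv), imidazole (7 equiv), DMF, rt
Reagents that add atoms: tert-butyldimethylsilyl chloride (TBSCl), CC(C)(C)[Si](C)(C)Cl
Why: Imidazole-promoted Corey silylation covers both phenols and the acid in one operation and creates no stereocentre.

**Step 4**
Reactants: 8 tert-butyldimethylsilyl 2,4-bis(tert-butyldimethylsilyloxy)benzoate
Product: 9 2,4-bis(tert-butyldimethylsilyloxy)benzoyl chloride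
Conditions: (COCl)2 (1.2 equiv), DMF (cat.), CH2Cl2, 0 °C to rt, used crude
Reagents that add atoms: oxalyl chloride, O=C(Cl)C(=O)Cl
Why: The Wissner–Grudzinskas conversion of a silyl ester into the acid chloride through the Vilsmeier chloroiminium salt runs under neutral conditions, so the two aryl silyl ethers survive.

**Step 5 (key step)**
Reactants: 3 1-[2,4,6-trihydroxy-3,5-bis(3-methylbut-2-enyl)phenyl]ethanone; 6 1,2-dibromo-3-methylbut-2-ene; 9 2,4-bis(tert-butyldimethylsilyloxy)benzoyl chloride
Product: 12 3-(2-bromo-3-methylbut-2-enyl)-2-[2,4-bis(tert-butyldimethylsilyloxy)phenyl]-5,7-dihydroxy-6,8-bis(3-methylbut-2-enyl)chromen-4-one, via chain-extended ketone 10 (not isolated), via 2-alkyl-1,3-diketone 11 (not isolated)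
Conditions: LiN(SiMe3)2 (4.3 equiv), THF, −78 to −10 °C; 6 (1.0 equiv), −78 to −20 °C; LiN(SiMe3)2 (2.2 equiv), −78 °C; 9 (1.1 equiv), −78 °C to rt; AcOH quench, solvent swap; PPTS (20 mol %), toluene, 4 Å MS, 80 °C
Reagents that add atoms: none
Why: Proposed new method: in the tetralithio derivative of 3 the last-formed and most basic site, the ketone enolate carbon, reacts first (Hauser polyanion rule), so the allylic bromide 6 alkylates the acetyl carbon rather than a phenoxide or a ring carbon, re-enolisation and C-aroylation by 9 then follow the Cushman polyanion flavone synthesis (a direct Baker–Venkataraman equivalent, the closest known reaction type), and mild acid cyclodehydration closes the pyrone without touching prenyl groups or silyl ethers; because the two ortho OH groups of 3 are mirror-related either closure gives the same flavone, the closure breaks the symmetry and makes the C6 and C8 prenyl groups different, and the transient racemic stereocentre of 11 is lost on dehydration.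

**Step 6**
Reactants: 12 3-(2-bromo-3-methylbut-2-enyl)-2-[2,4-bis(tert-butyldimethylsilyloxy)phenyl]-5,7-dihydroxy-6,8-bis(3-methylbut-2-enyl)chromen-4-one
Product: 14 3-(2-bromo-3-methylbut-2-enyl)-2-[2,4-bis(tert-butyldimethylsilyloxy)phenyl]-5-hydroxy-8,8-dimethyl-6-(3-methylbut-2-enyl)pyrano[2,3-h]chromen-4-one, via ortho-quinone methide 13 (not isolated)
Conditions: DDQ (1.05 equiv), 1,4-dioxane, rt to 60 °C
Reagents that add atoms: none
Why: DDQ dehydrogenation of an ortho-prenylphenol (hydride abstraction to the dearomatised ortho-quinone methide 13, then oxa-6π electrocyclisation) should start at the C8 prenyl group, because only the C7=O/C8 methide keeps both the pyrone conjugation and the chelated 5-OH, in line with C8 being the kinetic site of Mannich and halogenation reactions of 5,7-dihydroxyflavones, while the bromoalkene and the silyl ethers are inert.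

**Step 7**
Reactants: 14 3-(2-bromo-3-methylbut-2-enyl)-2-[2,4-bis(tert-butyldimethylsilyloxy)phenyl]-5-hydroxy-8,8-dimethyl-6-(3-methylbut-2-enyl)pyrano[2,3-h]chromen-4-one
Product: 16 5'-deoxyisocycloheterophyllin (oxepine closed; 4'-OH free), via desilylated bromide 15 (not isolated)
Conditions: CsF (4 equiv), CuI (20 mol %), 1,10-phenanthroline (40 mol %), DMF, argon, rt then 90 °C; pH 7 buffer work-up
Reagents that add atoms: none
Why: Fluoride frees both ring B phenoxides and the 2'-phenoxide, held next to the vinyl bromide, closes the seven-membered ring by Ullmann-type intramolecular O-vinylation (7-exo) under monovalent copper catalysis without moving the double bond, a coupling known to tolerate hindered 2-bromo-3-methylbut-2-ene-type halides, while the 4'- and 5-oxygens cannot reach the bromide.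

**Step 8**
Reactants: 16 5'-deoxyisocycloheterophyllin
Product: 18 isocycloheterophyllin, via ortho-quinone 17 (not isolated)
Conditions: IBX (1.1 equiv), DMF, 0 °C to rt; then aq Na2S2O4, pH 7 phosphate buffer, rt
Reagents that add atoms: IBX (2-iodoxybenzoic acid), O=C1OI(=O)(O)c2ccccc12
Why: IBX transfers oxygen from pentavalent iodine to the less hindered ortho carbon C5' (para to the 2'-ether oxygen) of the only unchelated phenol, giving the dearomatised ortho-quinone 17 (Pettus-type phenol to ortho-quinone oxidation, reported for 4'-hydroxyflavonoids), and dithionite reduces 17 in the same flask to the catechol, while the chelated 5-OH has no free ortho position and the alkenes and the enol ether are not attacked at rt.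

**Compound list**
1 | 2,4,6-trihydroxyacetophenone | CC(=O)c1c(O)cc(O)cc1O | starting material
2 | prenyl bromide | CC(C)=CCBr | starting material
3 | 1-[2,4,6-trihydroxy-3,5-bis(3-methylbut-2-enyl)phenyl]ethanone | CC(=O)c1c(O)c(CC=C(C)C)c(O)c(CC=C(C)C)c1O | intermediate
4 | 3-methylbuta-1,2-diene | CC(C)=C=C | starting material
5 | 2,3-dibromo-3-methylbut-1-ene | C=C(Br)C(C)(C)Br | intermediate
6 | 1,2-dibromo-3-methylbut-2-ene | CC(C)=C(Br)CBr | intermediate
7 | 2,4-dihydroxybenzoic acid | OC(=O)c1ccc(O)cc1O | starting material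
8 | tert-butyldimethylsilyl 2,4-bis(tert-butyldimethylsilyloxy)benzoate | CC(C)(C)[Si](C)(C)OC(=O)c1ccc(O[Si](C)(C)C(C)(C)C)cc1O[Si](C)(C)C(C)(C)C | intermediate
9 | 2,4-bis(tert-butyldimethylsilyloxy)benzoyl chloride | O=C(Cl)c1ccc(O[Si](C)(C)C(C)(C)C)cc1O[Si](C)(C)C(C)(C)C | intermediate
10 | 4-bromo-5-methyl-1-[2,4,6-trihydroxy-3,5-bis(3-methylbut-2-enyl)phenyl]hex-4-en-1-one | CC(C)=C(Br)CCC(=O)c1c(O)c(CC=C(C)C)c(O)c(CC=C(C)C)c1O | intermediate
11 | 2-(2-bromo-3-methylbut-2-enyl)-1-[2,4-bis(tert-butyldimethylsilyloxy)phenyl]-3-[2,4,6-trihydroxy-3,5-bis(3-methylbut-2-enyl)phenyl]propane-1,3-dione (racemic) | CC(C)=C(Br)CC(C(=O)c1ccc(O[Si](C)(C)C(C)(C)C)cc1O[Si](C)(C)C(C)(C)C)C(=O)c1c(O)c(CC=C(C)C)c(O)c(CC=C(C)C)c1O | intermediate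
12 | 3-(2-bromo-3-methylbut-2-enyl)-2-[2,4-bis(tert-butyldimethylsilyloxy)phenyl]-5,7-dihydroxy-6,8-bis(3-methylbut-2-enyl)chromen-4-one | CC(C)=CCc1c(O)c(CC=C(C)C)c2oc(-c3ccc(O[Si](C)(C)C(C)(C)C)cc3O[Si](C)(C)C(C)(C)C)c(CC(Br)=C(C)C)c(=O)c2c1O | intermediate
13 | ring A ortho-quinone methide (C7=O, C8=CH–CH=CMe2) of 12 | CC(C)=CCC1=C(O)C2=C(OC(c3ccc(O[Si](C)(C)C(C)(C)C)cc3O[Si](C)(C)C(C)(C)C)=C(CC(Br)=C(C)C)C2=O)C(=CC=C(C)C)C1=O | intermediate
14 | 3-(2-bromo-3-methylbut-2-enyl)-2-[2,4-bis(tert-butyldimethylsilyloxy)phenyl]-5-hydroxy-8,8-dimethyl-6-(3-methylbut-2-enyl)pyrano[2,3-h]chromen-4-one | CC(C)=CCc1c2OC(C)(C)C=Cc2c2oc(-c3ccc(O[Si](C)(C)C(C)(C)C)cc3O[Si](C)(C)C(C)(C)C)c(CC(Br)=C(C)C)c(=O)c2c1O | intermediate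
15 | 3-(2-bromo-3-methylbut-2-enyl)-2-(2,4-dihydroxyphenyl)-5-hydroxy-8,8-dimethyl-6-(3-methylbut-2-enyl)pyrano[2,3-h]chromen-4-one (present as cesium phenoxide) | CC(C)=CCc1c2OC(C)(C)C=Cc2c2oc(-c3ccc(O)cc3O)c(CC(Br)=C(C)C)c(=O)c2c1O | intermediate
16 | 5'-deoxyisocycloheterophyllin | CC(C)=CCc1c2c(c3oc4c(c(=O)c3c1O)CC(=C(C)C)Oc1cc(O)ccc1-4)C=CC(C)(C)O2 | intermediate
17 | ring B 4',5'-ortho-quinone of the target | CC(C)=CCc1c2c(c3oc4c(c(=O)c3c1O)CC(=C(C)C)OC1=CC(=O)C(=O)C=C1-4)C=CC(C)(C)O2 | intermediate
18 | isocycloheterophyllin | CC(C)=CCc1c2c(c3oc4c(c(=O)c3c1O)CC(=C(C)C)Oc1cc(O)c(O)cc1-4)C=CC(C)(C)O2 | target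

**Totals**
Total step count: 8. Longest linear sequence: 6 steps (7 → 8 → 9 → 12 → 14 → 16 → 18).

**Three steps most likely to fail**

Step 5. Enolisation of the triphenoxide may be incomplete. Bromide 6 may then alkylate a prenyl-bearing ring carbon to give a dearomatised gem-dialkyl product, or alkylate the side chain twice.

Fallback: build the side chain by electrophilic acylation of the arene instead of polyanion alkylation. It sets out from 6, which alkylates LiCH2CN (MeCN, LiN(iPr)2, THF, −78 °C) to give 4-bromo-5-methylhex-4-enenitrile F1. A Houben–Hoesch reaction of F1 with phloroglucinol (ZnCl2, HCl gas, Et2O, 0 °C) gives 4-bromo-5-methyl-1-(2,4,6-trihydroxyphenyl)hex-4-en-1-iminium chloride F2. Hot water hydrolyses F2 to 4-bromo-5-methyl-1-(2,4,6-trihydroxyphenyl)hex-4-en-1-one F3. C-diprenylation of F3 with 2 under the conditions of step 1 comes back to the route at 10, now isolated. Only the precedented aroylation and cyclodehydration half of step 5 is then run on 10.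

Step 6. DDQ may attack the C6 prenyl group competitively and give the linear 6,7-pyrano isomer.

Fallback: make the pyran by annulation at a carbon that has no alternative, instead of choosing between two prenyl groups. It sets out from 1, which is mono-prenylated with one equivalent of 2 (KOH, H2O) to give 1-[2,4,6-trihydroxy-3-(3-methylbut-2-enyl)phenyl]ethanone F4. The step 5 protocol with 6 and 9 then passes through two intermediates:
- 4-bromo-5-methyl-1-[2,4,6-trihydroxy-3-(3-methylbut-2-enyl)phenyl]hex-4-en-1-one F5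
- 2-(2-bromo-3-methylbut-2-enyl)-1-[2,4-bis(tert-butyldimethylsilyloxy)phenyl]-3-[2,4,6-trihydroxy-3-(3-methylbut-2-enyl)phenyl]propane-1,3-dione F6

Closure through the less hindered ortho OH gives 3-(2-bromo-3-methylbut-2-enyl)-2-[2,4-bis(tert-butyldimethylsilyloxy)phenyl]-5,7-dihydroxy-6-(3-methylbut-2-enyl)chromen-4-one F7, and the 8-prenyl isomer is removed by chromatography. Aldol-type condensation of F7 with 3-methylbut-2-enal (ethylenediammonium diacetate, toluene, reflux) can occur only at C8. It comes back to the route at 13, which electrocyclises to 14.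

Step 8. IBX may be too slow on a phenol para to the chromone, or may damage ring A or the enol ether.

Fallback: replace the dearomatising oxidation by formylation and aryl migration. It sets out from 16. Magnesium-mediated ortho-formylation (MgCl2, Et3N, paraformaldehyde, MeCN, reflux) at the less hindered C5' gives 5'-formyl-5'-deoxyisocycloheterophyllin F8. Dakin oxidation (H2O2, aq NaHCO3, THF, rt) gives the 5'-O-formate of isocycloheterophyllin F9. F9 is hydrolysed in the same basic medium and comes back to the route at 18.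

**Further compounds**
F1 | step 5 | 4-bromo-5-methylhex-4-enenitrile | CC(C)=C(Br)CCC#N
F2 | step 5 | 4-bromo-5-methyl-1-(2,4,6-trihydroxyphenyl)hex-4-en-1-iminium chloride | CC(C)=C(Br)CCC(=[NH2+])c1c(O)cc(O)cc1O.[Cl-]
F3 | step 5 | 4-bromo-5-methyl-1-(2,4,6-trihydroxyphenyl)hex-4-en-1-one | CC(C)=C(Br)CCC(=O)c1c(O)cc(O)cc1O
F4 | step 6 | 1-[2,4,6-trihydroxy-3-(3-methylbut-2-enyl)phenyl]ethanone | CC(=O)c1c(O)cc(O)c(CC=C(C)C)c1O
F5 | step 6 | 4-bromo-5-methyl-1-[2,4,6-trihydroxy-3-(3-methylbut-2-enyl)phenyl]hex-4-en-1-one | CC(C)=C(Br)CCC(=O)c1c(O)cc(O)c(CC=C(C)C)c1O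
F6 | step 6 | 2-(2-bromo-3-methylbut-2-enyl)-1-[2,4-bis(tert-butyldimethylsilyloxy)phenyl]-3-[2,4,6-trihydroxy-3-(3-methylbut-2-enyl)phenyl]propane-1,3-dione (racemic) | CC(C)=C(Br)CC(C(=O)c1ccc(O[Si](C)(C)C(C)(C)C)cc1O[Si](C)(C)C(C)(C)C)C(=O)c1c(O)cc(O)c(CC=C(C)C)c1O
F7 | step 6 | 3-(2-bromo-3-methylbut-2-enyl)-2-[2,4-bis(tert-butyldimethylsilyloxy)phenyl]-5,7-dihydroxy-6-(3-methylbut-2-enyl)chromen-4-one | CC(C)=CCc1c(O)cc2oc(-c3ccc(O[Si](C)(C)C(C)(C)C)cc3O[Si](C)(C)C(C)(C)C)c(CC(Br)=C(C)C)c(=O)c2c1O
F8 | step 8 | 5'-formyl-5'-deoxyisocycloheterophyllin | CC(C)=CCc1c2c(c3oc4c(c(=O)c3c1O)CC(=C(C)C)Oc1cc(O)c(C=O)cc1-4)C=CC(C)(C)O2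
F9 | step 8 | 5'-O-formate of isocycloheterophyllin | CC(C)=CCc1c2c(c3oc4c(c(=O)c3c1O)CC(=C(C)C)Oc1cc(O)c(OC=O)cc1-4)C=CC(C)(C)O2
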